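**Strategy.** The six-membered ring is disconnected between C1 and C6 and between C3 and C4. Read with C2 as a ketone and the side chain as an ester, C1–C2–C3 is the α-carbon, carbonyl and isopropyl γ-carbon of methyl isobutyrylacetate, a 1,3-bis-nucleophile; C6–C5–C4 is acrolein, a 1,3-bis-electrophile. One [3+3] Michael–aldol operation joins them and creates the ring, the quaternary gem-dimethyl carbon beside the future CHBr, and the keto ester that later becomes the tetrasubstituted vinyl bromide. The carbinol is then set by a ketoreductase, both ring C–Br bonds are made in one deoxybromination, and the ester is grown into the (S)-chloro-bromoethyl arm.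

Key step: step 1

Remark: ring atoms are numbered as in the target (C1 carries the side chain, C2 the vinylic bromine, C3 the two methyl groups, C4 the secondary bromine). The ketoreductase of step 3 is assumed to be selected from a commercial enzyme panel by screening for (4S) selectivity.

Step 1
Reactants: 1 methyl 4-methyl-3-oxopentanoate; 2 acrolein
Product: 4 methyl 4-hydroxy-3,3-dimethyl-2-oxocyclohexane-1-carboxylate, via Michael adduct 3 (not isolated)
Conditions: 2 (1.05 equiv, slow addition), Et3N (5 mol %), CH2Cl2, 0 °C; then DBU (1,8-diazabicyclo[5.4.0]undec-7-ene, 0.3 equiv), rt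
Reagents that add atoms: none
Why: Et3N-catalysed conjugate addition of the α-carbon of 1 (ring C1) to acrolein gives keto aldehyde 3, and DBU then lets the minor tetrasubstituted enolate on the isopropyl side (ring C3) add to the aldehyde carbon (ring C4). The closest known reaction type is the Robinson-type [3+3] Michael–aldol annulation of β-keto esters with enals, in which the γ-carbon closes the ring. The six-membered ring closes in a 6-(enolendo)-exo-trig aldol addition, and the quaternary C3 rules out dehydration, so the adduct should be a stable ketol. C1 and C4 form without control and are not meant to be controlled here: C1 becomes sp2 in step 4 and C4 is reset by steps 2 and 3. The selectivity needed is site selectivity, secured by the substrate: only the α-carbon of 1 is acidic enough for the Michael step, the ester offers no second enolisable carbon, and every other intramolecular aldol would close a four-membered ring. Lactol formation from the enol oxygen is reversible and should drain into the C–C closed product, while slow addition of acrolein suppresses a second conjugate addition.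

Step 2
Reactants: 4 methyl 4-hydroxy-3,3-dimethyl-2-oxocyclohexane-1-carboxylate
Product: 5 methyl 3,3-dimethyl-2,4-dioxocyclohexane-1-carboxylate
Conditions: n-Pr4N[RuO4] (5 mol %), N-methylmorpholine N-oxide (1.5 equiv), 4 Å molecular sieves, CH2Cl2, rt
Reagents that add atoms: none
Why: Perruthenate-catalysed oxidation of the hindered secondary alcohol erases the uncontrolled C4 centre under neutral conditions that leave the β-keto ester alone, and the dione cannot enolise between its carbonyls because C3 is quaternary.

Step 3
Reactants: 5 methyl 3,3-dimethyl-2,4-dioxocyclohexane-1-carboxylate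
Product: 6 methyl (4S)-4-hydroxy-3,3-dimethyl-2-oxocyclohexane-1-carboxylate
Conditions: ketoreductase (NADPH-dependent, (S)-selective), NADP+ (cat.), propan-2-ol (10% v/v), phosphate buffer pH 6.5, 30 °C
Reagents that add atoms: none
Why: Enzymatic carbonyl reduction by a ketoreductase, the enzyme class that reduces 2,2-disubstituted cyclohexane-1,3-diones to (S)-3-hydroxy ketones, should set C4 as S and distinguish the accessible C4 ketone from the enolised, doubly flanked C2 ketone, which no small hydride reagent would do (C1 stays a mixture and becomes sp2 in step 4).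

Step 4
Reactants: 6 methyl (4S)-4-hydroxy-3,3-dimethyl-2-oxocyclohexane-1-carboxylate
Product: 7 methyl (4R)-2,4-dibromo-3,3-dimethylcyclohex-1-ene-1-carboxylate
Conditions: PPh3 (2.6 equiv), Br2 (2.5 equiv), MeCN, 0 °C; then 6, Et3N (2.5 equiv), 0 → 60 °C
Reagents that add atoms: bromine, BrBr
Why: Ph3PBr2 turns both the C4 carbinol and the enol of the β-keto ester into oxyphosphonium ions; bromide should displace the first with inversion (S to R, deoxybromination of alcohols by phosphine dihalides, which tolerates neopentyl-type centres) and replace the second by addition–elimination at C2 (β-halo enone formation from 1,3-dicarbonyls), the alkene being forced to C1=C2 because C3 is quaternary.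

Step 5
Reactants: 7 methyl (4R)-2,4-dibromo-3,3-dimethylcyclohex-1-ene-1-carboxylate
Product: 9 2-bromo-1-[(4R)-2,4-dibromo-3,3-dimethylcyclohex-1-en-1-yl]ethan-1-one, via lithium hemiketal 8 (not isolated)
Conditions: CH2Br2 (3 equiv), MeLi·LiBr (2.5 equiv, slow addition), THF–Et2O, −78 °C; AcOH, −78 °C
Reagents that add atoms: dibromomethane, BrCBr
Why: Bromomethyllithium, generated in the presence of the ester, should add once to the ester carbonyl (halomethyllithium acylation by esters), the lithium hemiketal 8 persisting at −78 °C until the acidic quench releases the bromomethyl ketone, while the neopentylic and vinylic bromides are inert to the carbenoid at this temperature.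

Step 6
Reactants: 9 2-bromo-1-[(4R)-2,4-dibromo-3,3-dimethylcyclohex-1-en-1-yl]ethan-1-one
Product: 10 (1R)-2-bromo-1-[(4R)-2,4-dibromo-3,3-dimethylcyclohex-1-en-1-yl]ethan-1-ol
Conditions: (R)-2-methyl-CBS-oxazaborolidine [(3aR)-1-methyl-3,3-diphenylhexahydropyrrolo[1,2-c][1,3,2]oxazaborole] (0.2 equiv), BH3·SMe2 (0.7 equiv), THF, −20 °C; MeOH
Reagents that add atoms: none
Why: Corey–Bakshi–Shibata reduction, in which the (R)-oxazaborolidine–borane complex should bind the ketone with the bulky cyclohexenyl group as the large and CH2Br as the small substituent and deliver hydride to the face that gives the (R)-bromohydrin, under catalyst control and independent of the remote C4 centre.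

Step 7
Reactants: 10 (1R)-2-bromo-1-[(4R)-2,4-dibromo-3,3-dimethylcyclohex-1-en-1-yl]ethan-1-ol
Product: 11 (4R)-2,4-dibromo-1-[(1S)-2-bromo-1-chloroethyl]-3,3-dimethylcyclohex-1-ene
Conditions: PPh3 (1.5 equiv), hexachloroacetone (2 equiv), CH2Cl2, −30 → 0 °C
Reagents that add atoms: hexachloroacetone, ClC(Cl)(Cl)C(=O)C(Cl)(Cl)Cl
Why: Appel-type deoxychlorination, in which chloride should displace the alkoxyphosphonium ion in an SN2 step with inversion (R to S), the SN2′ path being blocked because the far alkene carbon carries bromine and adjoins the quaternary C3, and the electron-poor alkene and neighbouring CH2Br disfavouring ionisation.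

**Compound list**

1 | methyl 4-methyl-3-oxopentanoate | CC(C)C(=O)CC(=O)OC | starting material
2 | acrolein (prop-2-enal) | C=CC=O | starting material
3 | methyl 2-(2-methylpropanoyl)-5-oxopentanoate (racemic Michael adduct) | CC(C)C(=O)C(CCC=O)C(=O)OC | intermediate
4 | methyl 4-hydroxy-3,3-dimethyl-2-oxocyclohexane-1-carboxylate (mixture of stereoisomers) | COC(=O)C1CCC(O)C(C)(C)C1=O | intermediate
5 | methyl 3,3-dimethyl-2,4-dioxocyclohexane-1-carboxylate | COC(=O)C1CCC(=O)C(C)(C)C1=O | intermediate
6 | methyl (4S)-4-hydroxy-3,3-dimethyl-2-oxocyclohexane-1-carboxylate (C1 epimers) | CC1(C)C(=O)C(C(=O)OC)CC[C@@H]1O | intermediate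
7 | methyl (4R)-2,4-dibromo-3,3-dimethylcyclohex-1-ene-1-carboxylate | CC1(C)C(Br)=C(C(=O)OC)CC[C@H]1Br | intermediate
8 | lithium 2-bromo-1-[(4R)-2,4-dibromo-3,3-dimethylcyclohex-1-en-1-yl]-1-methoxyethan-1-olate (hemiketal adduct) | CC1(C)C(Br)=C(C([O-])(OC)CBr)CC[C@H]1Br.[Li+] | intermediate
9 | 2-bromo-1-[(4R)-2,4-dibromo-3,3-dimethylcyclohex-1-en-1-yl]ethan-1-one | CC1(C)C(Br)=C(C(=O)CBr)CC[C@H]1Br | intermediate
10 | (1R)-2-bromo-1-[(4R)-2,4-dibromo-3,3-dimethylcyclohex-1-en-1-yl]ethan-1-ol | CC1(C)C(Br)=C([C@@H](O)CBr)CC[C@H]1Br | intermediate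
11 | (4R)-2,4-dibromo-1-[(1S)-2-bromo-1-chloroethyl]-3,3-dimethylcyclohex-1-ene | CC1(C)C(Br)=C([C@H](Cl)CBr)CC[C@H]1Br | target

Total step count: 7. Longest linear sequence: 7 steps.

**Steps most likely to fail**

Step 4. At the neopentylic C4 the oxyphosphonium ion may lose a proton toward C5 or undergo a 1,2-shift faster than bromide displaces it, and the enol activation at the hindered C2 may stall. The fallback separates the two events and uses sulfonate chemistry. It sets out from 6: chloromethanesulfonyl chloride and pyridine at 0 °C should give methyl (4S)-4-[(chloromethanesulfonyl)oxy]-3,3-dimethyl-2-oxocyclohexane-1-carboxylate F1. LiBr in DMF at 60 °C should displace this small, strongly activating sulfonate with inversion to give methyl (4R)-4-bromo-3,3-dimethyl-2-oxocyclohexane-1-carboxylate F2. NaH and PhNTf2 in THF should give the enol triflate methyl (4R)-4-bromo-3,3-dimethyl-2-(trifluoromethanesulfonyloxy)cyclohex-1-ene-1-carboxylate F3. Triflate–bromide exchange with LiBr and catalytic [Cp*Ru(MeCN)3]OTf in 1,3-dimethyl-2-imidazolidinone then returns to the route at 7.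

Step 1. The Michael adduct may rest as its cyclic lactol, the aldehyde may self-condense, or a second conjugate addition may occur before the hindered tetrasubstituted enolate closes the ring. The fallback reverses the order of bond formation and sets out from 1. Me3SiCl and Et3N should give methyl 4-methyl-3-(trimethylsilyloxy)pent-2-enoate F4. LDA and then Me3SiCl at −78 °C should give the 1,3-bis(silyl enol ether) 1-methoxy-4-methyl-1,3-bis(trimethylsilyloxy)penta-1,3-diene F5. Acryloyl chloride in CH2Cl2 (−78 → 20 °C) should acylate its terminal carbon to give methyl 4,4-dimethyl-3,5-dioxohept-6-enoate F6. DBU should then close the ring by 6-endo-trig conjugate addition, returning to the route at 5, so that step 2 is not needed.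

Step 5. The tetrahedral adduct may collapse early and take up a second carbenoid, or bromine–lithium exchange may occur at the vinylic bromide. The fallback avoids organolithium reagents and sets out from 7. Me3SnOH in 1,2-dichloroethane at 80 °C should give (4R)-2,4-dibromo-3,3-dimethylcyclohex-1-ene-1-carboxylic acid F7. Oxalyl chloride with catalytic DMF should give (4R)-2,4-dibromo-3,3-dimethylcyclohex-1-ene-1-carbonyl chloride F8. Diazomethane in Et2O at 0 °C should give 2-diazo-1-[(4R)-2,4-dibromo-3,3-dimethylcyclohex-1-en-1-yl]ethan-1-one F9. HBr in acetic acid at 0 °C then returns to the route at 9.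

Further compounds
F1 | step 4 | methyl (4S)-4-[(chloromethanesulfonyl)oxy]-3,3-dimethyl-2-oxocyclohexane-1-carboxylate | CC1(C)C(=O)C(C(=O)OC)CC[C@@H]1OS(=O)(=O)CCl
F2 | step 4 | methyl (4R)-4-bromo-3,3-dimethyl-2-oxocyclohexane-1-carboxylate | CC1(C)C(=O)C(C(=O)OC)CC[C@H]1Br
F3 | step 4 | methyl (4R)-4-bromo-3,3-dimethyl-2-(trifluoromethanesulfonyloxy)cyclohex-1-ene-1-carboxylate | CC1(C)C(OS(=O)(=O)C(F)(F)F)=C(C(=O)OC)CC[C@H]1Br
F4 | step 1 | methyl 4-methyl-3-(trimethylsilyloxy)pent-2-enoate | COC(=O)C=C(O[Si](C)(C)C)C(C)C
F5 | step 1 | 1-methoxy-4-methyl-1,3-bis(trimethylsilyloxy)penta-1,3-diene | COC(O[Si](C)(C)C)=CC(O[Si](C)(C)C)=C(C)C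
F6 | step 1 | methyl 4,4-dimethyl-3,5-dioxohept-6-enoate | COC(=O)CC(=O)C(C)(C)C(=O)C=C
F7 | step 5 | (4R)-2,4-dibromo-3,3-dimethylcyclohex-1-ene-1-carboxylic acid | CC1(C)C(Br)=C(C(=O)O)CC[C@H]1Br
F8 | step 5 | (4R)-2,4-dibromo-3,3-dimethylcyclohex-1-ene-1-carbonyl chloride | CC1(C)C(Br)=C(C(=O)Cl)CC[C@H]1Br
F9 | step 5 | 2-diazo-1-[(4R)-2,4-dibromo-3,3-dimethylcyclohex-1-en-1-yl]ethan-1-one | CC1(C)C(Br)=C(C(=O)C=[N+]=[N-])CC[C@H]1Br
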